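**Strategy.** The route rests on cutting the flavone at C3 of the γ-pyranone (ring C). This lone methine sits between the ketone carbon C4 and the enol-ether carbon C2, each traceable to a carboxyl carbon, so ring C reduces to an A-ring salicylic acid, a B-ring benzoic acid and one ylide carbon. In the key step the silylated ylide 17 is C-acylated by silyl ester 13 (C3–C4) and the resulting acylphosphorane olefinates the adjacent aryl ester carbonyl (C2=C3), closing ring C in one flask. Precursor 13 is the trimethylsilyl ester of a tetrabenzyl-protected 2-(aroyloxy)benzoic acid, assembled by aroylating the salicylaldehyde and oxidising the formyl group afterwards.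

Key step: step 11

Remark: the target has no stereocentre and no configurationally stable axis (the C2–C1′ bond rotates freely), so it is achiral; nothing has to be set or resolved and the route contains no stereoselective step.

**Route**

Step 1
Reactants: 1 2,4,6-trihydroxybenzaldehyde
Product: 2 2,4-bis(benzyloxy)-6-hydroxybenzaldehyde
Conditions: BnBr (2.05 equiv), K2CO3 (2.2 equiv), DMF, 0 °C → rt
Reagents that add atoms: benzyl bromide, BrCc1ccccc1
Why: Williamson ether synthesis under stoichiometric control: the para-OH (most acidic) and one ortho-OH are alkylated, whereas the last ortho-OH is tied up in the hydrogen bond to the formyl oxygen and should stay free.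

Step 2
Reactants: 2 2,4-bis(benzyloxy)-6-hydroxybenzaldehyde
Product: 3 2,4-bis(benzyloxy)-3,5-dibromo-6-hydroxybenzaldehyde
Conditions: NBS (2.05 equiv), MeCN, 0 °C → rt, dark
Reagents that add atoms: N-bromosuccinimide, O=C1CCC(=O)N1Br
Why: Electrophilic aromatic bromination: C3 and C5 are the only ring CH positions and each is ortho/para to three oxygen donors, so two equivalents of NBS under ionic, light-excluded conditions should fill both without touching the benzylic CH2 groups.

Step 3
Reactants: 3 2,4-bis(benzyloxy)-3,5-dibromo-6-hydroxybenzaldehyde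
Product: 4 4,6-bis(benzyloxy)-2-hydroxy-3,5-dimethoxybenzaldehyde
Conditions: NaOMe (excess), CuBr (0.3 equiv), MeOH/DMF, 110 °C, Ar; then aq. HCl
Reagents that add atoms: sodium methoxide, [Na+].[O-]C
Why: Copper(I)-catalysed Ullmann-type methanolysis of aryl bromides, the usual entry to methoxy groups flanked by two oxygens on flavonoid A-rings; the phenoxide formed in situ turns the aldehyde into a vinylogous carboxylate that resists methoxide, and benzyl ethers are inert.

Step 4
Reactants: 5 2-hydroxy-6-methoxybenzoic acid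
Product: 7 3,6-dihydroxy-2-methoxybenzoic acid, via 3-carboxy-4-hydroxy-2-methoxyphenyl hydrogen sulfate 6 (not isolated)
Conditions: K2S2O8 (1.05 equiv), 10% aq. NaOH, 10–20 °C; acidify to pH 4, wash out unreacted 5 (Et2O); then conc. HCl, 80 °C, Na2SO3 (antioxidant)
Reagents that add atoms: potassium peroxodisulfate, [K+].[K+].[O-]S(=O)(=O)OOS(=O)(=O)[O-]
Why: Elbs persulfate oxidation: the phenoxide of 5 attacks peroxodisulfate through the carbon para to the phenoxide oxygen (C5, the only para position), and acid hydrolysis of aryl sulfate 6 unmasks the hydroquinone.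

Step 5
Reactants: 7 3,6-dihydroxy-2-methoxybenzoic acid
Product: 8 benzyl 3,6-bis(benzyloxy)-2-methoxybenzoate
Conditions: BnBr (3.5 equiv), K2CO3 (4 equiv), DMF, 60 °C, N2
Reagents that add atoms: benzyl bromide, BrCc1ccccc1
Why: Williamson O-alkylation of both phenoxides together with SN2 esterification of the carboxylate, run under nitrogen because the hydroquinone dianion is air-sensitive.

Step 6
Reactants: 8 benzyl 3,6-bis(benzyloxy)-2-methoxybenzoate
Product: 9 3,6-bis(benzyloxy)-2-methoxybenzoic acid
Conditions: KOH (excess), DMSO/H2O, 100 °C; then aq. HCl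
Reagents that add atoms: potassium hydroxide, [K+].[OH-]
Why: Saponification (acyl–oxygen cleavage) of the benzyl ester; the two ortho substituents slow hydroxide attack, hence hot aqueous DMSO, while the benzyl aryl ethers are untouched by base.

Step 7
Reactants: 4 4,6-bis(benzyloxy)-2-hydroxy-3,5-dimethoxybenzaldehyde; 9 3,6-bis(benzyloxy)-2-methoxybenzoic acid
Product: 11 3,5-bis(benzyloxy)-2-formyl-4,6-dimethoxyphenyl 3,6-bis(benzyloxy)-2-methoxybenzoate, via 3,6-bis(benzyloxy)-2-methoxybenzoyl chloride 10 (not isolated)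
Conditions: 9, (COCl)2 (1.5 equiv), cat. DMF, CH2Cl2, 0 °C → rt, evaporate; then 4, Et3N, DMAP (cat.), CH2Cl2, 0 °C → reflux
Reagents that add atoms: none
Why: Acid chloride formation through the chloroiminium catalyst followed by DMAP-catalysed O-acylation of the phenol (nucleophilic acyl substitution); acylating at the aldehyde stage avoids a free carboxylic acid that would give mixed anhydrides and a decarboxylation-prone trioxygenated salicylic acid.

Step 8
Reactants: 11 3,5-bis(benzyloxy)-2-formyl-4,6-dimethoxyphenyl 3,6-bis(benzyloxy)-2-methoxybenzoate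
Product: 12 4,6-bis(benzyloxy)-2-{[3,6-bis(benzyloxy)-2-methoxybenzoyl]oxy}-3,5-dimethoxybenzoic acid
Conditions: NaClO2, NaH2PO4, 2-methyl-2-butene (excess), t-BuOH/THF/H2O, 0 °C → rt
Reagents that add atoms: sodium chlorite, [Na+].[O-]Cl=O
Why: Pinnick (Lindgren) oxidation: chlorous acid converts the aldehyde into the acid at pH 3–4, where the aryl ester and benzyl ethers are stable, and 2-methyl-2-butene removes the hypochlorous acid that could chlorinate ring B.

Step 9
Reactants: 12 4,6-bis(benzyloxy)-2-{[3,6-bis(benzyloxy)-2-methoxybenzoyl]oxy}-3,5-dimethoxybenzoic acid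
Product: 13 trimethylsilyl 4,6-bis(benzyloxy)-2-{[3,6-bis(benzyloxy)-2-methoxybenzoyl]oxy}-3,5-dimethoxybenzoate
Conditions: HMDS (1.5 equiv), toluene, 70 °C; evaporate under Ar, used crude
Reagents that add atoms: hexamethyldisilazane, C[Si](C)(C)N[Si](C)(C)C
Why: O-silylation of the carboxylic acid with hexamethyldisilazane, which releases only ammonia, so evaporation should leave a salt-free and proton-free silyl ester for the ylide step.

Step 10
Reactants: 14 methyltriphenylphosphonium bromide
Product: 17 (trimethylsilyl)methylenetriphenylphosphorane, via methylenetriphenylphosphorane 15 (not isolated), via (trimethylsilylmethyl)triphenylphosphonium chloride 16 (not isolated)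
Conditions: n-BuLi (1.0 equiv), THF, 0 °C; TMSCl (1.0 equiv), 0 °C → rt; n-BuLi (1.0 equiv), 0 °C; solvent switch to toluene, Li salts filtered off under Ar, concentrated
Reagents that add atoms: chlorotrimethylsilane, C[Si](C)(C)Cl
Why: Deprotonation of the phosphonium salt to the methylene ylide, C-silylation with chlorotrimethylsilane and a second deprotonation of the more acidic α-silylphosphonium salt 16, the standard preparation of this isolable silyl-substituted Wittig reagent.

Step 11
Reactants: 13 trimethylsilyl 4,6-bis(benzyloxy)-2-{[3,6-bis(benzyloxy)-2-methoxybenzoyl]oxy}-3,5-dimethoxybenzoate; 17 (trimethylsilyl)methylenetriphenylphosphorane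
Product: 19 5,7-bis(benzyloxy)-2-[3,6-bis(benzyloxy)-2-methoxyphenyl]-6,8-dimethoxy-4H-chromen-4-one, via acylphosphorane 18 (not isolated)
Conditions: 17 (1.1–1.2 equiv), THF, 0 °C → rt; then toluene, 110 °C
Reagents that add atoms: none
Why: The ylide carbon of 17 adds to the silyl ester carbonyl of 13, trimethylsilanolate is expelled and strips the C-silyl group as hexamethyldisiloxane, leaving the stabilised acylphosphorane 18 (C3–C4 bond). On heating, the ylide carbon of 18 adds to the carbonyl of the neighbouring aryl ester in a 6-exo-trig closure, and the oxaphosphetane collapses with loss of triphenylphosphine oxide to give the C2=C3 enol-ether double bond and ring C. The closest known chemistry is the acylation of silylated phosphorus ylides by silyl esters combined with intramolecular Wittig olefination of esters, which is established as a one-pot chromone and flavone synthesis from silyl esters of O-acyl- and O-aroylsalicylic acids. No stereocentre is formed. The step needs chemoselective attack at the silyl ester and not at the aryl ester: the silyl ester is the activated acyl donor whose leaving group is consumed irreversibly by desilylation, whereas the aroyl carbonyl is buried between its 2-methoxy and 6-benzyloxy groups, and near-stoichiometric ylide at low temperature supports this, although the silyl ester carbonyl is itself flanked on both sides. Once 18 exists, ylide and ester carbonyl are held on adjacent ring positions, which should let the otherwise sluggish ester olefination proceed at reflux.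

Step 12
Reactants: 19 5,7-bis(benzyloxy)-2-[3,6-bis(benzyloxy)-2-methoxyphenyl]-6,8-dimethoxy-4H-chromen-4-one
Product: 20 5,7,3',6'-tetrahydroxy-6,8,2'-trimethoxyflavone
Conditions: H2 (1 atm), 10% Pd/C, THF/MeOH, rt; filtered and concentrated under Ar
Reagents that add atoms: none
Why: Palladium-catalysed hydrogenolysis of the four benzyl aryl ethers; at atmospheric pressure and room temperature the chromone C2=C3 bond (a doubly aryl-conjugated vinylogous ester) and the methyl ethers should survive, and the air-sensitive hydroquinone is kept under inert gas.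

**Compound list**

1 | 2,4,6-trihydroxybenzaldehyde | O=Cc1c(O)cc(O)cc1O | starting material
2 | 2,4-bis(benzyloxy)-6-hydroxybenzaldehyde | O=Cc1c(O)cc(OCc2ccccc2)cc1OCc1ccccc1 | intermediate
3 | 2,4-bis(benzyloxy)-3,5-dibromo-6-hydroxybenzaldehyde | O=Cc1c(O)c(Br)c(OCc2ccccc2)c(Br)c1OCc1ccccc1 | intermediate
4 | 4,6-bis(benzyloxy)-2-hydroxy-3,5-dimethoxybenzaldehyde | O=Cc1c(O)c(OC)c(OCc2ccccc2)c(OC)c1OCc1ccccc1 | intermediate
5 | 2-hydroxy-6-methoxybenzoic acid | COc1cccc(O)c1C(=O)O | starting material
6 | 3-carboxy-4-hydroxy-2-methoxyphenyl hydrogen sulfate (present as its salt in solution) | COc1c(OS(=O)(=O)O)ccc(O)c1C(=O)O | intermediate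
7 | 3,6-dihydroxy-2-methoxybenzoic acid | COc1c(O)ccc(O)c1C(=O)O | intermediate
8 | benzyl 3,6-bis(benzyloxy)-2-methoxybenzoate | COc1c(OCc2ccccc2)ccc(OCc2ccccc2)c1C(=O)OCc1ccccc1 | intermediate
9 | 3,6-bis(benzyloxy)-2-methoxybenzoic acid | COc1c(OCc2ccccc2)ccc(OCc2ccccc2)c1C(=O)O | intermediate
10 | 3,6-bis(benzyloxy)-2-methoxybenzoyl chloride | COc1c(OCc2ccccc2)ccc(OCc2ccccc2)c1C(=O)Cl | intermediate
11 | 3,5-bis(benzyloxy)-2-formyl-4,6-dimethoxyphenyl 3,6-bis(benzyloxy)-2-methoxybenzoate | COc1c(OCc2ccccc2)ccc(OCc2ccccc2)c1C(=O)Oc1c(C=O)c(OCc2ccccc2)c(OC)c(OCc2ccccc2)c1OC | intermediate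
12 | 4,6-bis(benzyloxy)-2-{[3,6-bis(benzyloxy)-2-methoxybenzoyl]oxy}-3,5-dimethoxybenzoic acid | COc1c(OCc2ccccc2)ccc(OCc2ccccc2)c1C(=O)Oc1c(C(=O)O)c(OCc2ccccc2)c(OC)c(OCc2ccccc2)c1OC | intermediate
13 | trimethylsilyl 4,6-bis(benzyloxy)-2-{[3,6-bis(benzyloxy)-2-methoxybenzoyl]oxy}-3,5-dimethoxybenzoate | C[Si](C)(C)OC(=O)c1c(OC(=O)c2c(OC)c(OCc3ccccc3)ccc2OCc2ccccc2)c(OC)c(OCc2ccccc2)c(OC)c1OCc1ccccc1 | intermediate
14 | methyltriphenylphosphonium bromide | C[P+](c1ccccc1)(c1ccccc1)c1ccccc1.[Br-] | starting material
15 | methylenetriphenylphosphorane | C=P(c1ccccc1)(c1ccccc1)c1ccccc1 | intermediate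
16 | (trimethylsilylmethyl)triphenylphosphonium chloride | C[Si](C)(C)C[P+](c1ccccc1)(c1ccccc1)c1ccccc1.[Cl-] | intermediate
17 | (trimethylsilyl)methylenetriphenylphosphorane | C[Si](C)(C)C=P(c1ccccc1)(c1ccccc1)c1ccccc1 | intermediate
18 | 3,5-bis(benzyloxy)-4,6-dimethoxy-2-[(triphenyl-λ5-phosphanylidene)acetyl]phenyl 3,6-bis(benzyloxy)-2-methoxybenzoate (acylphosphorane) | COc1c(OCc2ccccc2)ccc(OCc2ccccc2)c1C(=O)Oc1c(C(=O)C=P(c2ccccc2)(c2ccccc2)c2ccccc2)c(OCc2ccccc2)c(OC)c(OCc2ccccc2)c1OC | intermediate
19 | 5,7-bis(benzyloxy)-2-[3,6-bis(benzyloxy)-2-methoxyphenyl]-6,8-dimethoxy-4H-chromen-4-one | COc1c(OCc2ccccc2)ccc(OCc2ccccc2)c1-c1cc(=O)c2c(OCc3ccccc3)c(OC)c(OCc3ccccc3)c(OC)c2o1 | intermediate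
20 | 5,7,3',6'-tetrahydroxy-6,8,2'-trimethoxyflavone (achiral) | COc1c(O)ccc(O)c1-c1cc(=O)c2c(O)c(OC)c(O)c(OC)c2o1 | target

**Step count and risk**

Total step count: 12.
Longest linear sequence: 8 steps (steps 4, 5, 6, 7, 8, 9, 11, 12 from 5; the branch from 1 through steps 1, 2, 3, 7, 8, 9, 11, 12 is equally long).

Steps most likely to fail:

1. Step 11. The ylide may attack the aryl ester instead of the silyl ester and cleave the depside. Traces of moisture may hydrolyse the silyl ester and quench the ylide. The sequence may also stall at the acylphosphorane because addition to the shielded ester carbonyl is too slow. The fallback sets out from 4 (with acid chloride 10 made from 9 as in step 7) and comes back at 19, building ring C by enolate acylation and cyclodehydration instead. Addition of methylmagnesium bromide (excess, THF, 0 °C) to 4 should give racemic 1-[4,6-bis(benzyloxy)-2-hydroxy-3,5-dimethoxyphenyl]ethanol F1. Oxidation with activated MnO2 in CH2Cl2 should give 1-[4,6-bis(benzyloxy)-2-hydroxy-3,5-dimethoxyphenyl]ethanone F2. Its lithium dianion (LiHMDS, THF, −78 °C) is C-acylated by 10, the direct variant of the Baker–Venkataraman sequence, to 1-[4,6-bis(benzyloxy)-2-hydroxy-3,5-dimethoxyphenyl]-3-[3,6-bis(benzyloxy)-2-methoxyphenyl]propane-1,3-dione F3. Acid-catalysed cyclodehydration (cat. TsOH, toluene, reflux) then closes the pyranone to 19.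

2. Step 3. Hydrodebromination may compete, substitution may stay incomplete at the bromine flanked by two benzyloxy groups, and the aldehyde may erode in hot methoxide. The fallback sets out from 1 and comes back at 4; it introduces the two ring oxygens by aldehyde-to-phenol oxidation instead of C–Br substitution.
   - Vilsmeier–Haack formylation of 1 (POCl3, DMF) should give 2,4,6-trihydroxybenzene-1,3-dicarbaldehyde F4.
   - Perbenzylation (BnBr, K2CO3, DMF) gives 2,4,6-tris(benzyloxy)benzene-1,3-dicarbaldehyde F5.
   - Baeyer–Villiger oxidation with mCPBA gives 2,4,6-tris(benzyloxy)-1,3-phenylene diformate F6, which is methanolysed (K2CO3, MeOH) to 2,4,6-tris(benzyloxy)benzene-1,3-diol F7.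
   - Methylation (MeI, K2CO3, acetone) gives 1,3,5-tris(benzyloxy)-2,4-dimethoxybenzene F8.
   - Vilsmeier–Haack formylation at the single ring CH gives 2,4,6-tris(benzyloxy)-3,5-dimethoxybenzaldehyde F9.
   - Chelation-controlled mono-debenzylation ortho to the formyl group (MgBr2·OEt2, toluene/Et2O) returns 4.

3. Step 4. Sulfate radicals may over-oxidise the electron-rich phenoxide to dark polymeric material while conversion to the para-sulfate stays low. The fallback sets out from 5 and comes back at 8, replacing persulfate hydroxylation by quinone formation and reduction. Selective carboxylate alkylation (BnBr, KHCO3, DMF, rt) should give benzyl 2-hydroxy-6-methoxybenzoate F10. Teuber oxidation with Fremy's salt (KH2PO4 buffer, H2O/acetone) gives the para-quinone benzyl 2-methoxy-3,6-dioxocyclohexa-1,4-diene-1-carboxylate F11. Dithionite reduction (Na2S2O4, EtOAc/H2O) gives benzyl 3,6-dihydroxy-2-methoxybenzoate F12. Double O-benzylation (BnBr, K2CO3, DMF) then gives 8.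

**Further compounds**

F1 | step 11 | racemic 1-[4,6-bis(benzyloxy)-2-hydroxy-3,5-dimethoxyphenyl]ethanol | CC(O)c1c(O)c(OC)c(OCc2ccccc2)c(OC)c1OCc1ccccc1
F2 | step 11 | 1-[4,6-bis(benzyloxy)-2-hydroxy-3,5-dimethoxyphenyl]ethanone | CC(=O)c1c(O)c(OC)c(OCc2ccccc2)c(OC)c1OCc1ccccc1
F3 | step 11 | 1-[4,6-bis(benzyloxy)-2-hydroxy-3,5-dimethoxyphenyl]-3-[3,6-bis(benzyloxy)-2-methoxyphenyl]propane-1,3-dione | COc1c(OCc2ccccc2)ccc(OCc2ccccc2)c1C(=O)CC(=O)c1c(O)c(OC)c(OCc2ccccc2)c(OC)c1OCc1ccccc1
F4 | step 3 | 2,4,6-trihydroxybenzene-1,3-dicarbaldehyde | O=Cc1c(O)cc(O)c(C=O)c1O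
F5 | step 3 | 2,4,6-tris(benzyloxy)benzene-1,3-dicarbaldehyde | O=Cc1c(OCc2ccccc2)cc(OCc2ccccc2)c(C=O)c1OCc1ccccc1
F6 | step 3 | 2,4,6-tris(benzyloxy)-1,3-phenylene diformate | O=COc1c(OCc2ccccc2)cc(OCc2ccccc2)c(OC=O)c1OCc1ccccc1
F7 | step 3 | 2,4,6-tris(benzyloxy)benzene-1,3-diol | Oc1c(OCc2ccccc2)cc(OCc2ccccc2)c(O)c1OCc1ccccc1
F8 | step 3 | 1,3,5-tris(benzyloxy)-2,4-dimethoxybenzene | COc1c(OCc2ccccc2)cc(OCc2ccccc2)c(OC)c1OCc1ccccc1
F9 | step 3 | 2,4,6-tris(benzyloxy)-3,5-dimethoxybenzaldehyde | COc1c(OCc2ccccc2)c(C=O)c(OCc2ccccc2)c(OC)c1OCc1ccccc1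
F10 | step 4 | benzyl 2-hydroxy-6-methoxybenzoate | COc1cccc(O)c1C(=O)OCc1ccccc1
F11 | step 4 | benzyl 2-methoxy-3,6-dioxocyclohexa-1,4-diene-1-carboxylate | COC1=C(C(=O)OCc2ccccc2)C(=O)C=CC1=O
F12 | step 4 | benzyl 3,6-dihydroxy-2-methoxybenzoate | COc1c(O)ccc(O)c1C(=O)OCc1ccccc1
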